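## Retrosynthetic overview

1. 13 ⇒ 12 ⇒ 11: after the key step only two unmaskings remain, fluoride removal of a 3-O,2'-O-silylene and chelation-directed cleavage of the 5-OMe group.
2. 11 ⇒ 10: C2–C1' is cut as a C–H/C–H pair. In the forward sense an anodic dehydrogenative coupling joins two donor-type carbons (the enol β-carbon C2 of ring C and the phenol ortho-carbon of 3-methoxyphenol) inside a silaketal.
3. Enabling feature: O3 on C3 (ring C) and O2' on C2' (ring B) sit on the two atoms next to the C2–C1' bond (array O3–C3=C2–C1'=C2'–O2'), so one tBu2Si atom ties both partners into a seven-membered closure. The 4'-OMe is para to C1', and C3 lies between O3 and C4=O (captodative radical site).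
4. 10 ⇒ 3-hydroxy-5,7,8-trimethoxychromone 7 + 3-methoxyphenol 8 + tBu2Si(OTf)2; 7 ⇒ enaminone 4 ⇒ acetophenone 3 ⇒ 1,2,3,5-tetramethoxybenzene 1.
5. Ring order: A bought (1); C closed in step 3 (O1–C2 bond); B bought (8); the temporary dioxasilepine ring is closed in step 6 and opened in step 8.

Key step: step 6

Remark on the chemistry: the target has no stereocentre and no configurationally stable axis. It is achiral, so no enantiocontrol is needed.

## Route

Step 1
Reactants: 1 1,2,3,5-tetramethoxybenzene
Product: 3 2-hydroxy-3,4,6-trimethoxyacetophenone, via tetramethoxyacetophenone 2 (not isolated)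
Conditions: AcCl, AlCl3, CH2Cl2, 0 °C → rt; then 1 M HCl
Reagents that add atoms: acetyl chloride, CC(=O)Cl
Why: Friedel–Crafts acylation at one of the two equivalent free positions of 1, followed in the same flask by chelation-directed AlCl3 ether cleavage of the ortho methoxy group crowded between the acetyl group and the neighbouring methoxy group, should give the hydrogen-bonded o-hydroxyacetophenone.

Step 2
Reactants: 3 2-hydroxy-3,4,6-trimethoxyacetophenone
Product: 4 (E)-3-(dimethylamino)-1-(2-hydroxy-3,4,6-trimethoxyphenyl)prop-2-en-1-one
Conditions: DMF-DMA, toluene, 100 °C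
Reagents that add atoms: N,N-dimethylformamide dimethyl acetal, COC(OC)N(C)C
Why: Condensation of the methyl ketone with the amide acetal (enaminone formation) is the standard C1 homologation of o-hydroxyacetophenones, should leave the chelated phenol untouched, and should give the thermodynamic E-alkene.

Step 3
Reactants: 4 (E)-3-(dimethylamino)-1-(2-hydroxy-3,4,6-trimethoxyphenyl)prop-2-en-1-one
Product: 6 5,7,8-trimethoxy-4-oxo-4H-chromen-3-yl benzoate, via benzoyloxy enaminone 5 (not isolated)
Conditions: (BzO)2, MeCN, 80 °C
Reagents that add atoms: dibenzoyl peroxide, O=C(OOC(=O)c1ccccc1)c1ccccc1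
Why: The α-C–H acyloxylation of tertiary o-hydroxyaryl enaminones with diaroyl peroxides, followed by addition–elimination of the phenol at the β-carbon with loss of dimethylamine, is a known domino chromone annulation that installs O3 and closes ring C in one step.

Step 4
Reactants: 6 5,7,8-trimethoxy-4-oxo-4H-chromen-3-yl benzoate
Product: 7 3-hydroxy-5,7,8-trimethoxy-4H-chromen-4-one
Conditions: p-TsOH·H2O (cat.), MeOH, reflux
Reagents that add atoms: none
Why: Acid-catalysed transesterification of the activated enol benzoate should free the 3-OH group while avoiding the base-induced opening of the 2-unsubstituted pyranone ring.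

Step 5
Reactants: 7 3-hydroxy-5,7,8-trimethoxy-4H-chromen-4-one; 8 3-methoxyphenol
Product: 10 di-tert-butyl(3-methoxyphenoxy)[(5,7,8-trimethoxy-4-oxo-4H-chromen-3-yl)oxy]silane, via aryloxysilyl triflate 9 (not isolated)
Conditions: 8, tBu2Si(OTf)2, 2,6-lutidine, CH2Cl2, −78 → 0 °C; then 7, Et3N, DMAP (cat.), 0 °C → rt
Reagents that add atoms: di-tert-butylsilyl bis(trifluoromethanesulfonate), CC(C)(C)[Si](OS(=O)(=O)C(F)(F)F)(OS(=O)(=O)C(F)(F)F)C(C)(C)C
Why: In this stepwise silyl ether formation (unsymmetrical silaketal synthesis) the phenol displaces the first triflate quickly in the cold, whereas the second, now hindered triflate should react only once the acidic enol 7 is added with a stronger base, which should keep symmetrical silaketals low.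

Step 6
Reactants: 10 di-tert-butyl(3-methoxyphenoxy)[(5,7,8-trimethoxy-4-oxo-4H-chromen-3-yl)oxy]silane
Product: 11 3-O,2'-O-(di-tert-butylsilanediyl)-3,2'-dihydroxy-5,7,8,4'-tetramethoxyflavone (seven-membered 1,3,2-dioxasilepine fused to rings B and C)
Conditions: BDD anode, Pt cathode, undivided cell, Bu3MeN·O3SOMe (0.1 M), HFIP–CH2Cl2 9:1, 5 mM, 2.5 mA cm−2, 2.2 F mol−1, rt
Reagents that add atoms: none
Why: Proposed new method: one-electron anodic oxidation of 10 should give a radical cation whose hole equilibrates between the resorcinol-type ring and the O1–C2=C3–O3 ene-diether unit; the aryl carbon para to OMe and ortho to OSi then attacks C2, whose charge is stabilised by O1, leaving a captodative radical at C3 between O3 and C4=O, after which loss of the Wheland proton, a second electron and the C2 proton restores both π-systems while HFIP is reduced to H2 at the cathode. The closest known reaction types are the oxidative coupling of silyl bis-enol ethers across the same O–Si–O bridge, the anodic dehydrogenative cross-coupling of free or silyl-protected phenols with arenes in HFIP at BDD, the intramolecular anodic enol ether–arene coupling, and the palladium-catalysed closure of the same di-tert-butyl dioxasilepine ring from o-bromoaryloxy(aryloxy)silanes, but none of them has been shown on C2–H of a 3-oxychromone. The only ring closed is the temporary seven-membered ring C2–C3–O3–Si–O2'–C2'–C1', formally a 7-endo-trig attack on C2=C3 that the angle compression of the two tert-butyl groups should favour. No stereocentre is formed, and the twisted C2–C1' axis of 11 is stereochemically irrelevant because it rotates freely once the tether is gone. The step needs cross- rather than homo-coupling and the correct ring B position: the tether makes the cross-coupling intramolecular and lets only the two ortho carbons reach C2, and of these the one between OSi and OMe is sterically shielded while the other is also para to OMe. It further needs ring A and the product to survive, which should be secured by the carbonyl deactivation of ring A, by high dilution against intermolecular attack at C6–H, by a medium free of water and methanol that offers no nucleophile for 5,8-quinone formation, and by a product whose enol and phenol oxygens stay silylated in a twisted ring.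

Step 7
Reactants: 11 3-O,2'-O-(di-tert-butylsilanediyl)-3,2'-dihydroxy-5,7,8,4'-tetramethoxyflavone
Product: 12 3-O,2'-O-(di-tert-butylsilanediyl)-3,5,2'-trihydroxy-7,8,4'-trimethoxyflavone
Conditions: BCl3 (1 M in CH2Cl2), CH2Cl2, −78 → 0 °C; then H2O
Reagents that add atoms: none
Why: Chelation-directed Lewis-acid ether cleavage through the six-membered C4=O···B···O5 chelate is the standard selective 5-O-demethylation of polymethoxyflavones; masking O3 keeps boron away from a competing 3-O chelate, and any premature loss of the silylene would be harmless because step 8 removes it anyway.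

Step 8
Reactants: 12 3-O,2'-O-(di-tert-butylsilanediyl)-3,5,2'-trihydroxy-7,8,4'-trimethoxyflavone
Product: 13 3,5,2'-trihydroxy-7,8,4'-trimethoxyflavone
Conditions: HF·pyridine, THF, 0 °C → rt (polypropylene vessel)
Reagents that add atoms: none
Why: Fluoride-induced cleavage of the di-tert-butylsilylene, with an enolate and a phenolate as good leaving groups at silicon, should free 3-OH and 2'-OH together under mildly acidic, non-oxidising conditions that the flavonol tolerates.

## Compound list

1 | 1,2,3,5-tetramethoxybenzene | COc1cc(OC)c(OC)c(OC)c1 | starting material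
2 | 2,3,4,6-tetramethoxyacetophenone | CC(=O)c1c(OC)cc(OC)c(OC)c1OC | intermediate
3 | 2-hydroxy-3,4,6-trimethoxyacetophenone | CC(=O)c1c(OC)cc(OC)c(OC)c1O | intermediate
4 | (E)-3-(dimethylamino)-1-(2-hydroxy-3,4,6-trimethoxyphenyl)prop-2-en-1-one | CN(C)/C=C/C(=O)c1c(OC)cc(OC)c(OC)c1O | intermediate
5 | 2-benzoyloxy-3-(dimethylamino)-1-(2-hydroxy-3,4,6-trimethoxyphenyl)prop-2-en-1-one (alkene geometry not fixed) | CN(C)C=C(OC(=O)c1ccccc1)C(=O)c1c(OC)cc(OC)c(OC)c1O | intermediate
6 | 5,7,8-trimethoxy-4-oxo-4H-chromen-3-yl benzoate | O=C(Oc1coc2c(OC)c(OC)cc(OC)c2c1=O)c1ccccc1 | intermediate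
7 | 3-hydroxy-5,7,8-trimethoxy-4H-chromen-4-one | O=c1c(O)coc2c(OC)c(OC)cc(OC)c12 | intermediate
8 | 3-methoxyphenol | COc1cccc(O)c1 | starting material
9 | di-tert-butyl(3-methoxyphenoxy)silyl trifluoromethanesulfonate | COc1cccc(O[Si](OS(=O)(=O)C(F)(F)F)(C(C)(C)C)C(C)(C)C)c1 | intermediate
10 | di-tert-butyl(3-methoxyphenoxy)[(5,7,8-trimethoxy-4-oxo-4H-chromen-3-yl)oxy]silane | COc1cccc(O[Si](Oc2coc3c(OC)c(OC)cc(OC)c3c2=O)(C(C)(C)C)C(C)(C)C)c1 | intermediate
11 | 3-O,2'-O-(di-tert-butylsilanediyl)-3,2'-dihydroxy-5,7,8,4'-tetramethoxyflavone | COc1ccc2c(c1)O[Si](C(C)(C)C)(C(C)(C)C)Oc1c-2oc2c(OC)c(OC)cc(OC)c2c1=O | intermediate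
12 | 3-O,2'-O-(di-tert-butylsilanediyl)-3,5,2'-trihydroxy-7,8,4'-trimethoxyflavone | COc1ccc2c(c1)O[Si](C(C)(C)C)(C(C)(C)C)Oc1c-2oc2c(OC)c(OC)cc(O)c2c1=O | intermediate
13 | 3,5,2'-trihydroxy-7,8,4'-trimethoxyflavone | COc1ccc(-c2oc3c(OC)c(OC)cc(O)c3c(=O)c2O)c(O)c1 | target

## Step count and risks

Total step count: 8. Longest linear sequence: 8 steps (1 → 13); 8 enters at step 5.

**Step 6 (Proposed new method).**
- Risks: the hole may stay on ring A and lead to intermolecular coupling at C6–H, or to oxidative loss of the para-related 5- and 8-methyl groups.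
- The seven-membered closure may also be too slow to compete with solvolysis of the Si–O bonds, and the product may be oxidised further.
- The fallback is known, redox-neutral chemistry in which a halide sets the polarity. It sets out from 7 and comes back at 11.
- Commercial 2-bromo-5-methoxyphenol is treated with tBu2Si(OTf)2 and 2,6-lutidine as in step 5 to give (2-bromo-5-methoxyphenoxy)di-tert-butylsilyl trifluoromethanesulfonate F1.
- F1 is trapped with 7 (Et3N, DMAP) to give (2-bromo-5-methoxyphenoxy)di-tert-butyl[(5,7,8-trimethoxy-4-oxo-4H-chromen-3-yl)oxy]silane F2.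
- A silicon-tethered palladium-catalysed intramolecular C–H arylation (Pd(OAc)2, PCy3·HBF4, PivOH cat., K2CO3, DMA, 100 °C) should then close C2–C1' and give 11. This reaction type is known for unsymmetrical o-biphenols through the same dioxasilepine ring.

**Step 5.**
- Risks: double substitution and ligand scrambling at the bis-electrophilic silicon may give symmetrical silaketals, and the silyl triflate may hydrolyse before the enol arrives.
- The fallback builds the two Si–O bonds from a monofunctional silane with a purifiable intermediate. It sets out from 8 and comes back at 9, and from there reaches 10.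
- 8 is silylated with tBu2SiHCl (imidazole, DMF, rt) to give di-tert-butyl(3-methoxyphenoxy)silane F3, which is purified.
- The Si–H bond is chlorinated without touching the electron-rich ring (C2Cl6, PdCl2 cat., THF, rt) to give chlorodi-tert-butyl(3-methoxyphenoxy)silane F4.
- AgOTf in CH2Cl2 converts F4 into 9 free of any bis-triflate, and addition of 7, Et3N and DMAP then gives 10.

**Step 3.**
- Risks: the peroxide may attack the very electron-rich ring at its free position, or the hindered 2,6-disubstituted aryl ketone may slow the acyloxylation so that plain cyclisation to the 3-unsubstituted chromone takes over.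
- The fallback separates ring closure from oxygenation. It sets out from 4 and comes back at 7.
- 4 is cyclised with conc. HCl in CH2Cl2 to 5,7,8-trimethoxy-4H-chromen-4-one F5.
- F5 is epoxidised with dimethyldioxirane (acetone–CH2Cl2, 0 °C) to racemic cis-2,3-epoxy-5,7,8-trimethoxychroman-4-one F6.
- F6 isomerises to 7 on treatment with catalytic p-TsOH in CH2Cl2, by opening at C2 and loss of the C2 proton.

## Further compounds

F1 | step 6 | (2-bromo-5-methoxyphenoxy)di-tert-butylsilyl trifluoromethanesulfonate | COc1ccc(Br)c(O[Si](OS(=O)(=O)C(F)(F)F)(C(C)(C)C)C(C)(C)C)c1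
F2 | step 6 | (2-bromo-5-methoxyphenoxy)di-tert-butyl[(5,7,8-trimethoxy-4-oxo-4H-chromen-3-yl)oxy]silane | COc1ccc(Br)c(O[Si](Oc2coc3c(OC)c(OC)cc(OC)c3c2=O)(C(C)(C)C)C(C)(C)C)c1
F3 | step 5 | di-tert-butyl(3-methoxyphenoxy)silane | COc1cccc(O[SiH](C(C)(C)C)C(C)(C)C)c1
F4 | step 5 | chlorodi-tert-butyl(3-methoxyphenoxy)silane | COc1cccc(O[Si](Cl)(C(C)(C)C)C(C)(C)C)c1
F5 | step 3 | 5,7,8-trimethoxy-4H-chromen-4-one | COc1cc(OC)c2c(=O)ccoc2c1OC
F6 | step 3 | cis-2,3-epoxy-5,7,8-trimethoxychroman-4-one (racemic, one enantiomer drawn) | O=C1[C@H]2O[C@H]2Oc2c(OC)c(OC)cc(OC)c21
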